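The hexamer (rings F, A, B, C, D, E from the gem-dimethyl end) is cut at central ring C. The key step exploits its pattern, oxygen on C1, C3 and C5, carbon on C2, C4 and C6 (two bridging CH2 groups, one butanoyl): four ring carbons come from a dialkylated cyclohexane-1,3-dione, two from an alkoxy ynone. A 1,3-bis(silyloxy)cyclohexa-1,3-diene carrying the F–A–B arm at C2 and the D–E arm at its terminus adds to 1-methoxyhex-1-yn-3-one and then loses ethene. One operation forms two ring C bonds, closes the aromatic ring, joins trimer and dimer and brings in the butanoyl group. The arms are methyl ethers; ring F is silylated only transiently.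

Key step: step 16

Remarks on the chemistry
- Abbreviations: "D–E arm" is the (3-butanoyl-5-[(3-butanoyl-2,4,6-trimethoxy-5-methylphenyl)methyl]-2,4,6-trimethoxyphenyl)methyl group. "F–A–B arm" is the corresponding ring B benzyl group carrying ring A and ring F (SMILES in the list).
- Assumption: 1,3-dione 19 and ring F are drawn as single tautomers. The centres in 17, 18, 19 and 25 are racemic and disappear when ring C becomes aromatic; the target has no stereocentre.
- The alkynyl ether is the methyl ether. It has no beta hydrogen, so it cannot fragment to a ketene by a retro-ene loss of alkene at the temperature of step 16. It also gives ring C the same protecting group as the arms.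
- Ring F is kept as the free enolised triketone through the arm chemistry, because a bis-enol ether of this ring would be attacked by the amine catalyst of steps 5 and 13. It is capped only in step 14 and released in step 17.
- The D–E arm is attached first, with strong base acting on a ketone-free vinylogous ester. The F–A–B arm follows under neutral organocatalysis, so the butanoyl groups never meet excess strong base.

Step 1
Reactants: 1 1,3,5-trimethoxybenzene; 2 butanoyl chloride
Product: 3 1-(2,4,6-trimethoxyphenyl)butan-1-one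
Conditions: AlCl3 (1.1 equiv), CH2Cl2, −10 → 0 °C
Reagents that add atoms: none
Why: Friedel–Crafts acylation of a symmetrical, strongly activated arene should stop after one acyl group because the ketone deactivates the ring, and the low temperature avoids cleavage of the ortho methyl ethers.

Step 2
Reactants: 3 1-(2,4,6-trimethoxyphenyl)butan-1-one (two molecules are joined by one formaldehyde carbon; charged at four molecules per formaldehyde, the surplus recovered)
Product: 4 bis(3-butanoyl-2,4,6-trimethoxyphenyl)methane
Conditions: (CH2O)n (0.25 equiv CH2O per 3), CF3CO2H, CH2Cl2, rt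
Reagents that add atoms: formaldehyde (as paraformaldehyde), C=O; 1-(2,4,6-trimethoxyphenyl)butan-1-one (the second molecule of 3 that enters the product), CCCC(=O)c1c(OC)cc(OC)cc1OC
Why: Acid-mediated methylene bridging, in which one molecule of 3 is hydroxymethylated at a position flanked by two methoxy groups and the resulting benzylic cation is captured by a second molecule of 3 (Friedel–Crafts benzylation), so that two ketones and one formaldehyde give 4 and water, the surplus of 3 holding the condensation at the dimer.

Step 3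
Reactants: 4 bis(3-butanoyl-2,4,6-trimethoxyphenyl)methane
Product: 5 bis(3-butanoyl-5-formyl-2,4,6-trimethoxyphenyl)methane
Conditions: Cl2CHOCH3 (3 equiv), TiCl4 (5 equiv), CH2Cl2, −10 → 0 °C; then H2O
Reagents that add atoms: dichloromethyl methyl ether, COC(Cl)Cl; water, O
Why: Rieche formylation should take place once on each ring, at its single free position, which three methoxy groups activate and the twisted ketone hardly deactivates.

Step 4
Reactants: 6 1-(2,4,6-trihydroxyphenyl)butan-1-one
Product: 7 2-butanoyl-3,5-dihydroxy-4,4-dimethylcyclohexa-2,5-dien-1-one (butanoylfilicinic acid, ring F)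
Conditions: NaOCH3 (3.2 equiv), CH3I (2.2 equiv), CH3OH, 0 °C → rt; then dilute HCl
Reagents that add atoms: iodomethane, CI
Why: Twofold C-methylation of the phloroglucinol polyanion at one ring carbon, the classical entry to acylfilicinic acids, should dearomatise the ring to the geminal dimethyl triketone, which is separated from mono- and trimethylated congeners.

Step 5
Reactants: 5 bis(3-butanoyl-5-formyl-2,4,6-trimethoxyphenyl)methane (2.5 equiv, excess recovered); 7 butanoylfilicinic acid
Product: 8 ring F–A–B aldehyde: ring B is 3-butanoyl-2,4,6-trimethoxybenzaldehyde, its C5 is joined by CH2 to ring A (1-butanoyl-2,4,6-trimethoxybenzene), whose other free carbon is joined by CH2 to C6 of ring F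
Conditions: (S)-pyrrolidine-2-carboxylic acid (L-proline, 20 mol%), diethyl 2,6-dimethyl-1,4-dihydropyridine-3,5-dicarboxylate (Hantzsch ester, 1.1 equiv), CH2Cl2, rt → 35 °C
Reagents that add atoms: none
Why: Organocatalytic reductive Knoevenagel alkylation: the aldehyde condenses at the only C–H acidic carbon of 7 (C6, between the carbonyl and an enol) and the dihydropyridine reduces the alkylidene in situ, the excess of dialdehyde favouring the mono-adduct.

Step 6
Reactants: 9 1,3,5-trimethoxy-2-methylbenzene (2,4,6-trimethoxytoluene); 2 butanoyl chloride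
Product: 10 1-(2,4,6-trimethoxy-3-methylphenyl)butan-1-one (ring E)
Conditions: AlCl3 (1.1 equiv), CH2Cl2, −10 → 0 °C
Reagents that add atoms: none
Why: Friedel–Crafts acylation at one of the two equivalent free positions gives a single ketone.

Step 7
Reactants: 10 1-(2,4,6-trimethoxy-3-methylphenyl)butan-1-one
Product: 11 1-[3-(bromomethyl)-2,4,6-trimethoxy-5-methylphenyl]butan-1-one
Conditions: (CH2O)n (3 equiv), HBr (33% in CH3CO2H), rt
Reagents that add atoms: formaldehyde (as paraformaldehyde), C=O; hydrogen bromide, Br
Why: Bromomethylation (Blanc-type haloalkylation), well known for 1,3,5-trimethoxybenzenes, should occur at the only free position and leave a fully substituted ring that cannot be attacked again.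

Step 8
Reactants: 11 1-[3-(bromomethyl)-2,4,6-trimethoxy-5-methylphenyl]butan-1-one; 3 1-(2,4,6-trimethoxyphenyl)butan-1-one (3 equiv, excess recovered)
Product: 12 1-{3-[(3-butanoyl-2,4,6-trimethoxy-5-methylphenyl)methyl]-2,4,6-trimethoxyphenyl}butan-1-one (rings D–E, one free position on ring D)
Conditions: AgOSO2CF3 (1.1 equiv), 2,6-di-tert-butyl-4-methylpyridine (1.2 equiv), CH2Cl2, −40 → 0 °C, dark
Reagents that add atoms: none
Why: Silver-assisted ionisation gives a trimethoxybenzyl cation that cannot alkylate its own fully substituted ring and should benzylate 3 (Friedel–Crafts benzylation), the hindered base removing the acid that could scramble the bridge and the excess of 3 limiting double benzylation.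

Step 9
Reactants: 12 ring D–E ketone
Product: 13 3-butanoyl-5-[(3-butanoyl-2,4,6-trimethoxy-5-methylphenyl)methyl]-2,4,6-trimethoxybenzaldehyde
Conditions: Cl2CHOCH3 (1.5 equiv), TiCl4 (3 equiv), CH2Cl2, −10 → 0 °C; then H2O
Reagents that add atoms: dichloromethyl methyl ether, COC(Cl)Cl; water, O
Why: Rieche formylation at the last free aromatic position (ring D), ring E being fully substituted.

Step 10
Reactants: 13 ring D–E aldehyde
Product: 14 1-{3-[(3-butanoyl-2,4,6-trimethoxy-5-methylphenyl)methyl]-5-(hydroxymethyl)-2,4,6-trimethoxyphenyl}butan-1-one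
Conditions: NaBH4 (1 equiv), CH3OH/THF, 0 °C, 20 min
Reagents that add atoms: none
Why: Chemoselective hydride reduction of the aldehyde, the two aryl ketones being flanked by two ortho methoxy groups and reacting far more slowly.

Step 11
Reactants: 14 ring D–E benzyl alcohol
Product: 15 1-{3-(bromomethyl)-5-[(3-butanoyl-2,4,6-trimethoxy-5-methylphenyl)methyl]-2,4,6-trimethoxyphenyl}butan-1-one (right-arm bromide, used crude)
Conditions: PBr3 (0.4 equiv), CH2Cl2, 0 °C
Reagents that add atoms: phosphorus tribromide, BrP(Br)Br
Why: Conversion of an electron-rich benzylic alcohol into the bromide through its phosphite, a substitution that is fast for a benzyl position with three donor methoxy groups.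

Step 12
Reactants: 16 3-ethoxycyclohex-2-en-1-one (1.1 equiv); 15 right-arm bromide
Product: 18 4-[(D–E arm)]cyclohexane-1,3-dione (racemic), via 6-alkylated 3-ethoxycyclohexenone 17 (not isolated)
Conditions: LiN(iPr)2 (1.05 equiv), THF, −78 °C; 15 added last, −78 → −30 °C; then 2 M HCl, THF, rt
Reagents that add atoms: water, O
Why: Stork–Danheiser alkylation: kinetic deprotonation of the vinylogous ester at C6 and SN2 attack on the activated benzylic bromide at low temperature, where the hindered aryl ketones of 15 are neither attacked nor deprotonated at a competitive rate, then acid hydrolysis of the enol ether; the new centre is racemic and is lost in step 14.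

Step 13
Reactants: 18 4-[(D–E arm)]cyclohexane-1,3-dione; 8 ring F–A–B aldehyde
Product: 19 2-[(F–A–B arm)]-4-[(D–E arm)]cyclohexane-1,3-dione (enol form, racemic)
Conditions: (S)-pyrrolidine-2-carboxylic acid (L-proline, 20 mol%), diethyl 2,6-dimethyl-1,4-dihydropyridine-3,5-dicarboxylate (1.1 equiv), CH2Cl2, rt → 35 °C
Reagents that add atoms: none
Why: Reductive Knoevenagel alkylation at C2, the only carbon between two carbonyl groups; ring F has no free carbon and the butanoyl ketones do not condense under these neutral conditions.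

Step 14
Reactants: 19 2,4-dialkylated cyclohexane-1,3-dione
Product: 20 1,3-bis(trimethylsilyloxy)cyclohexa-1,3-diene with the F–A–B arm at C2 and the D–E arm at C4, ring F as its 3,5-bis(trimethylsilyl) ether (used crude)
Conditions: Me3SiOSO2CF3 (4.4 equiv), Et3N (6 equiv), CH2Cl2, −20 °C → rt, 6 h; hexane–toluene, filtration under argon
Reagents that add atoms: trimethylsilyl trifluoromethanesulfonate, C[Si](C)(C)OS(=O)(=O)C(F)(F)F
Why: Soft enolisation: the silyl triflate caps the enols of rings C and F, silylates the remaining ring C carbonyl, and the amine removes a proton from the bis(silyloxy)allyl cation; under these equilibrating conditions the more substituted dienol ether, with the double bond toward the carbon bearing the D–E arm, should predominate, as for other 2,4-dialkylcyclohexane-1,3-diones.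

Step 15
Reactants: 21 2-chloro-1,1-dimethoxyethane; 22 N-methoxy-N-methylbutanamide
Product: 24 1-methoxyhex-1-yn-3-one, via lithium methoxyacetylide 23 (not isolated)
Conditions: LiN(C2H5)2 (3.1 equiv), THF, 0 °C; then 22, −78 → −20 °C; cold aqueous NH4Cl
Reagents that add atoms: none
Why: Two eliminations and a deprotonation convert the chloroacetal into the lithium alkynyl ether (the standard entry to methoxyacetylene), and acylation with the Weinreb amide stops at the ketone because the chelated tetrahedral adduct survives until work-up.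

Step 16
Reactants: 20 bis(silyloxy)cyclohexadiene; 24 1-methoxyhex-1-yn-3-one (3 equiv)
Product: 26 protected hexamer with ring C as 1-butanoyl-2-methoxy-4,6-bis(trimethylsilyloxy)benzene carrying the D–E arm at C3 and the F–A–B arm at C5, via bicyclo[2.2.2]octadiene adduct 25 (not isolated)
Conditions: mesitylene, 2,6-di-tert-butyl-4-methylphenol (1 mol%), sealed tube, argon, 130 °C, then 170 °C
Reagents that add atoms: none
Why: Thermal [4+2] cycloaddition of the electron-rich dioxygenated diene (C1 to C4 of 20) with the acyl-activated alkyne gives bicyclo[2.2.2]octa-2,5-diene 25, and a retro-Diels–Alder reaction then expels the C5–C6 bridge as ethene, driven by aromatisation. This is the Alder–Rickert reaction, known for 1,3-bis(silyloxy)cyclohexa-1,3-dienes, including 2,4-dialkylated ones, with acetylenic esters and ketones. Ring C is closed by intermolecular cycloaddition, which bonds the arm-bearing terminus to the methoxy-bearing alkyne carbon and the siloxy-bearing terminus to the acyl-bearing carbon; no stereocentre remains, since both bridgeheads of racemic 25 become aromatic carbons. Only regioselectivity is needed: the unoxygenated terminus, made the nucleophilic end by both siloxy groups, pairs with the beta carbon of the ynone, which stays the electrophilic end despite its methoxy donor, and this places the three ring C oxygens 1,3,5. The methyl alkynyl ether cannot lose an alkene to form a ketene, so it should survive the temperature that a fully substituted diene and a donor-substituted alkyne require. Ring F as its bis-silyl ether and the hindered aryl ketones have no reactive diene or dienophile and remain spectators.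

Step 17
Reactants: 26 protected hexamer
Product: 27 CNP0309827.0 (target)
Conditions: BBr3 (30 equiv), CH2Cl2, −78 → 0 °C; CH3OH, then H2O
Reagents that add atoms: none
Why: Lewis-acid ether cleavage: BBr3 should remove all thirteen aryl methyl ethers, nine of them assisted by chelation to an ortho butanoyl group, and the four silyl groups are lost with the hydrogen bromide formed on quenching.

Compound list
1 | 1,3,5-trimethoxybenzene | COc1cc(OC)cc(OC)c1 | starting material
2 | butanoyl chloride | CCCC(=O)Cl | starting material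
3 | 1-(2,4,6-trimethoxyphenyl)butan-1-one | CCCC(=O)c1c(OC)cc(OC)cc1OC | intermediate
4 | bis(3-butanoyl-2,4,6-trimethoxyphenyl)methane | CCCC(=O)c1c(OC)cc(OC)c(Cc2c(OC)cc(OC)c(C(=O)CCC)c2OC)c1OC | intermediate
5 | bis(3-butanoyl-5-formyl-2,4,6-trimethoxyphenyl)methane | CCCC(=O)c1c(OC)c(C=O)c(OC)c(Cc2c(OC)c(C=O)c(OC)c(C(=O)CCC)c2OC)c1OC | intermediate
6 | 1-(2,4,6-trihydroxyphenyl)butan-1-one | CCCC(=O)c1c(O)cc(O)cc1O | starting material
7 | 2-butanoyl-3,5-dihydroxy-4,4-dimethylcyclohexa-2,5-dien-1-one | CCCC(=O)C1=C(O)C(C)(C)C(O)=CC1=O | intermediate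
8 | ring F–A–B aldehyde (ring B benzaldehyde, CH2 to ring A, CH2 to C6 of ring F) | CCCC(=O)C1=C(O)C(C)(C)C(O)=C(Cc2c(OC)c(C(=O)CCC)c(OC)c(Cc3c(OC)c(C(=O)CCC)c(OC)c(C=O)c3OC)c2OC)C1=O | intermediate
9 | 1,3,5-trimethoxy-2-methylbenzene | Cc1c(OC)cc(OC)cc1OC | starting material
10 | 1-(2,4,6-trimethoxy-3-methylphenyl)butan-1-one | CCCC(=O)c1c(OC)cc(OC)c(C)c1OC | intermediate
11 | 1-[3-(bromomethyl)-2,4,6-trimethoxy-5-methylphenyl]butan-1-one | CCCC(=O)c1c(OC)c(CBr)c(OC)c(C)c1OC | intermediate
12 | 1-{3-[(3-butanoyl-2,4,6-trimethoxy-5-methylphenyl)methyl]-2,4,6-trimethoxyphenyl}butan-1-one | CCCC(=O)c1c(OC)cc(OC)c(Cc2c(OC)c(C)c(OC)c(C(=O)CCC)c2OC)c1OC | intermediate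
13 | 3-butanoyl-5-[(3-butanoyl-2,4,6-trimethoxy-5-methylphenyl)methyl]-2,4,6-trimethoxybenzaldehyde | CCCC(=O)c1c(OC)c(C=O)c(OC)c(Cc2c(OC)c(C)c(OC)c(C(=O)CCC)c2OC)c1OC | intermediate
14 | 1-{3-[(3-butanoyl-2,4,6-trimethoxy-5-methylphenyl)methyl]-5-(hydroxymethyl)-2,4,6-trimethoxyphenyl}butan-1-one | CCCC(=O)c1c(OC)c(CO)c(OC)c(Cc2c(OC)c(C)c(OC)c(C(=O)CCC)c2OC)c1OC | intermediate
15 | 1-{3-(bromomethyl)-5-[(3-butanoyl-2,4,6-trimethoxy-5-methylphenyl)methyl]-2,4,6-trimethoxyphenyl}butan-1-one | CCCC(=O)c1c(OC)c(CBr)c(OC)c(Cc2c(OC)c(C)c(OC)c(C(=O)CCC)c2OC)c1OC | intermediate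
16 | 3-ethoxycyclohex-2-en-1-one | CCOC1=CC(=O)CCC1 | starting material
17 | 3-ethoxy-6-[(D–E arm)]cyclohex-2-en-1-one, racemic | CCOC1=CC(=O)C(Cc2c(OC)c(C(=O)CCC)c(OC)c(Cc3c(OC)c(C)c(OC)c(C(=O)CCC)c3OC)c2OC)CC1 | intermediate (not isolated)
18 | 4-[(D–E arm)]cyclohexane-1,3-dione, racemic | O=C1CC(=O)C(Cc2c(OC)c(C(=O)CCC)c(OC)c(Cc3c(OC)c(C)c(OC)c(C(=O)CCC)c3OC)c2OC)CC1 | intermediate
19 | 2-[(F–A–B arm)]-4-[(D–E arm)]cyclohexane-1,3-dione, enol form, racemic | OC1=C(Cc2c(OC)c(C(=O)CCC)c(OC)c(Cc3c(OC)c(C(=O)CCC)c(OC)c(CC4=C(O)C(C)(C)C(O)=C(C(=O)CCC)C4=O)c3OC)c2OC)C(=O)C(Cc5c(OC)c(C(=O)CCC)c(OC)c(Cc6c(OC)c(C)c(OC)c(C(=O)CCC)c6OC)c5OC)CC1 | intermediate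
20 | 1,3-bis(trimethylsilyloxy)cyclohexa-1,3-diene, F–A–B arm at C2, D–E arm at C4, ring F as bis(trimethylsilyl) ether | C[Si](C)(C)OC1=C(Cc2c(OC)c(C(=O)CCC)c(OC)c(Cc3c(OC)c(C(=O)CCC)c(OC)c(CC4=C(O[Si](C)(C)C)C(C)(C)C(O[Si](C)(C)C)=C(C(=O)CCC)C4=O)c3OC)c2OC)C(O[Si](C)(C)C)=C(Cc5c(OC)c(C(=O)CCC)c(OC)c(Cc6c(OC)c(C)c(OC)c(C(=O)CCC)c6OC)c5OC)CC1 | intermediate
21 | 2-chloro-1,1-dimethoxyethane | COC(CCl)OC | starting material
22 | N-methoxy-N-methylbutanamide | CCCC(=O)N(C)OC | starting material
23 | lithium methoxyacetylide | [Li]C#COC | intermediate (not isolated)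
24 | 1-methoxyhex-1-yn-3-one | CCCC(=O)C#COC | intermediate
25 | bicyclo[2.2.2]octa-2,5-diene adduct (bridgeheads bear OSiMe3 and the D–E arm; racemic, relative configuration fixed by the bicycle) | C[Si](C)(C)OC12CCC(Cc3c(OC)c(C(=O)CCC)c(OC)c(Cc4c(OC)c(C)c(OC)c(C(=O)CCC)c4OC)c3OC)(C(OC)=C1C(=O)CCC)C(O[Si](C)(C)C)=C2Cc5c(OC)c(C(=O)CCC)c(OC)c(Cc6c(OC)c(C(=O)CCC)c(OC)c(CC7=C(O[Si](C)(C)C)C(C)(C)C(O[Si](C)(C)C)=C(C(=O)CCC)C7=O)c6OC)c5OC | intermediate (not isolated)
26 | protected hexamer, ring C as bis(trimethylsilyloxy) methoxy butanoyl arene | CCCC(=O)c1c(O[Si](C)(C)C)c(Cc2c(OC)c(C(=O)CCC)c(OC)c(Cc3c(OC)c(C(=O)CCC)c(OC)c(CC4=C(O[Si](C)(C)C)C(C)(C)C(O[Si](C)(C)C)=C(C(=O)CCC)C4=O)c3OC)c2OC)c(O[Si](C)(C)C)c(Cc5c(OC)c(C(=O)CCC)c(OC)c(Cc6c(OC)c(C)c(OC)c(C(=O)CCC)c6OC)c5OC)c1OC | intermediate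
27 | CNP0309827.0 | CCCC(=O)C1=C(O)C(C)(C)C(O)=C(Cc2c(O)c(Cc3c(O)c(Cc4c(O)c(Cc5c(O)c(Cc6c(O)c(C)c(O)c(C(=O)CCC)c6O)c(O)c(C(=O)CCC)c5O)c(O)c(C(=O)CCC)c4O)c(O)c(C(=O)CCC)c3O)c(O)c(C(=O)CCC)c2O)C1=O | target

Total step count: 17. Longest linear sequence: 11 steps (steps 6, 7, 8, 9, 10, 11, 12, 13, 14, 16, 17).

Steps most likely to fail

Step 16. The cycloaddition joins a fully substituted diene terminus to a donor-substituted alkyne and may be slower than thermal loss of silyl groups from the diene or oligomerisation of the ynone, so that little adduct reaches the extrusion stage. The fallback gives up the cycloaddition and brings ring C in as the preformed aromatic ketone; it sets out from 3. Silver-promoted Friedel–Crafts benzylation of 3 (threefold excess) with bromide 15 (AgOSO2CF3, 2,6-di-tert-butyl-4-methylpyridine, CH2Cl2) should give the ring C–D–E ketone F1, which keeps one free position on ring C. Reductive Friedel–Crafts coupling of F1 with aldehyde 8 (Et3SiH, CF3CO2H, CH2Cl2, 0 °C → rt) should then give the fully assembled pentadecamethyl ether F2, the diarylmethyl cation being reduced by the silane. BBr3 dealkylation of F2 returns to the route at target 27.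

Step 14. The proton may be lost from the unsubstituted ring methylene instead of from the carbon bearing the D–E arm. The arm would then sit on the ethano bridge and be expelled with the alkene in step 16.

Step 17. Thirteen ether cleavages in one operation may stall at the four hindered methoxy groups para to the butanoyl groups, or the acid formed may scramble the methylene bridges on prolonged exposure. The fallback is a staged deprotection that sets out from 26. BCl3 (CH2Cl2, −78 → 0 °C) should cleave only the nine methyl ethers ortho to a butanoyl group by chelation, and aqueous work-up removes the silyl groups, to give the tetramethyl ether F3. The remaining four ethers are then cleaved by the thiol-assisted method (AlCl3, C2H5SH, CH2Cl2, 0 °C → rt), which returns to the route at target 27.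

Further compounds
F1 | step 16 | 1-{3-[(D–E arm)]-2,4,6-trimethoxyphenyl}butan-1-one (rings C–D–E, one free position on ring C) | CCCC(=O)c1c(OC)cc(OC)c(Cc2c(OC)c(C(=O)CCC)c(OC)c(Cc3c(OC)c(C)c(OC)c(C(=O)CCC)c3OC)c2OC)c1OC
F2 | step 16 | pentadecamethyl ether of the target (rings A to E as trimethyl ethers, ring F free) | CCCC(=O)c1c(OC)c(Cc2c(OC)c(C(=O)CCC)c(OC)c(Cc3c(OC)c(C(=O)CCC)c(OC)c(CC4=C(O)C(C)(C)C(O)=C(C(=O)CCC)C4=O)c3OC)c2OC)c(OC)c(Cc5c(OC)c(C(=O)CCC)c(OC)c(Cc6c(OC)c(C)c(OC)c(C(=O)CCC)c6OC)c5OC)c1OC
F3 | step 17 | tetramethyl ether of the target (one methoxy group para to butanoyl on each of rings A, B, D and E) | CCCC(=O)C1=C(O)C(C)(C)C(O)=C(Cc2c(OC)c(Cc3c(OC)c(Cc4c(O)c(Cc5c(OC)c(Cc6c(OC)c(C)c(O)c(C(=O)CCC)c6O)c(O)c(C(=O)CCC)c5O)c(O)c(C(=O)CCC)c4O)c(O)c(C(=O)CCC)c3O)c(O)c(C(=O)CCC)c2O)C1=O
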